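The five-membered ring of the indane (C1, C2, C3, C3a, C7a) is made by contracting the cyclohexene ring of an achiral 4-aryl-1,2-dihydronaphthalene. The step exploits the exocyclic C1–C(=O)Ar bond: the carbonyl carbon starts as a ring atom bonded to the future C7a. A chiral aryl-λ3-iodane adds to the styrenic C=C, methanol adds, and C7a shifts to the neighbouring CH, which becomes the C1 stereocentre, while the expelled carbon emerges as the ketone dimethyl ketal. C1 then relays its configuration: a 2,3-diaryl-1H-indene is built on the contracted ring and hydrogenated anti to the C1 side chain, which gives the all-cis array.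

Key step: step 3

Remark 1: the target SMILES is read as the all-cis (1R,2R,3R) indane. C1–H is α to the ketone and this isomer is not expected to be the thermodynamic one, so the ketone stays masked as a ketal from its creation to the last operation.
Remark 2: ArI* is (R,R)-2-iodo-1,3-bis[1-(mesitylcarbamoyl)ethoxy]benzene, Cc1cc(C)c(NC(=O)[C@@H](C)Oc2cccc(O[C@H](C)C(=O)Nc3c(C)cc(C)cc3C)c2I)c(C)c1. It is assumed to deliver (R)-8; if the sense of induction is the opposite, its (S,S)-antipode is used in the same way.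

Step 1
Reactants: 1 N-methoxy-N-methylcyclopropanecarboxamide; 2 [4-(benzyloxy)phenyl]magnesium bromide (THF solution)
Product: 3 [4-(benzyloxy)phenyl](cyclopropyl)methanone
Conditions: THF, 0 °C → rt; aq. NH4Cl
Reagents that add atoms: none
Why: Weinreb ketone synthesis; the chelated tetrahedral intermediate should prevent a second addition.

Step 2
Reactants: 4 1,3-bis(benzyloxy)-5-bromobenzene; 3 [4-(benzyloxy)phenyl](cyclopropyl)methanone
Product: 7 6,8-bis(benzyloxy)-4-[4-(benzyloxy)phenyl]-1,2-dihydronaphthalene, via [3,5-bis(benzyloxy)phenyl]lithium 5 (not isolated), via rac-[3,5-bis(benzyloxy)phenyl][4-(benzyloxy)phenyl](cyclopropyl)methanol 6 (not isolated)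
Conditions: 4, n-BuLi, THF, −78 °C; add 3, −78 → 0 °C; aq. NH4Cl; crude 6, Bi(OTf)3 (5 mol%), CH2Cl2, 0 °C → rt
Reagents that add atoms: none
Why: Bromine–lithium exchange and 1,2-addition give the diaryl(cyclopropyl)carbinol, whose cation should be opened at a cyclopropane CH2 by the only nucleophilic ortho carbon (ortho/para to the two benzyloxy groups) of the resorcinol ring in a cyclopropylcarbinyl–homoallyl rearrangement/Friedel–Crafts annulation, so the six-membered ring forms with the ethers at C6 and C8; no stereocentre remains.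

Step 3
Reactants: 7 6,8-bis(benzyloxy)-4-[4-(benzyloxy)phenyl]-1,2-dihydronaphthalene
Product: 8 (R)-4,6-bis(benzyloxy)-1-{[4-(benzyloxy)phenyl](dimethoxy)methyl}indane
Conditions: ArI* (1.2 equiv), mCPBA (1.1 equiv), TsOH·H2O (1.2 equiv), CH2Cl2–CF3CH2OH, rt, 1 h; then −78 °C, MeOH–HC(OMe)3, add 7, −78 → −40 °C; Et3N quench
Reagents that add atoms: methanol, CO
Why: The λ3-iodane made in situ adds to C3 of the styrenic C3=C4 bond of 7, methanol captures the diaryl-stabilised C4 cation anti to iodine, and the ring-fusion carbon C4a then shifts from C4 to C3 with loss of ArI* (inversion at C3); the resulting aryl(methoxy)carbenium ion is trapped by methanol as the dimethyl ketal. The closest known reactions are the iodine(III)-mediated oxidative ring contraction of 1,2-dihydronaphthalenes to indanes (also run with chiral iodanes and with the iodane generated in situ) and the enantioselective oxidative rearrangement of 1,1-diarylalkenes. The five-membered ring is not closed by a cyclisation: it forms by a suprafacial 1,2-aryl shift through a phenonium-like (3-exo-type) transition state, the six-membered ring giving up C4 to the side chain. The only new stereocentre, C1 of the indane (old C3), is fixed by the face on which the chiral iodane binds the alkene (reagent control), followed by stereospecific inversion in the shift. The step needs migration of the ring carbon C4a in preference to the electronically better 4-benzyloxyphenyl group; anti addition of iodane and methanol secures this, because in the trans adduct only the C4–C4a ring bond, never the exocyclic aryl, can lie antiperiplanar to C3–I. The ketal and not the ketone is formed, so C1–H is not acidic in the steps that follow.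

Step 4
Reactants: 8 (R)-4,6-bis(benzyloxy)-1-{[4-(benzyloxy)phenyl](dimethoxy)methyl}indane
Product: 9 (R)-5,7-bis(benzyloxy)-3-{[4-(benzyloxy)phenyl](dimethoxy)methyl}indan-1-one
Conditions: DDQ (2.5 equiv), CH2Cl2–pH 7 phosphate buffer, 0 °C → rt
Reagents that add atoms: water, O
Why: Benzylic oxidation by hydride abstraction; only the CH2 on the ring carbon ortho/para to the two benzyloxy groups gives a stabilised cation (C1–H sits on the carbon meta to both), water traps it and the electron-rich benzylic alcohol should be oxidised on to the ketone, while the buffer protects the ketal.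

Step 5
Reactants: 9 (R)-5,7-bis(benzyloxy)-3-{[4-(benzyloxy)phenyl](dimethoxy)methyl}indan-1-one; 10 1-(benzyloxy)-4-bromobenzene
Product: 11 (2S,3R)-5,7-bis(benzyloxy)-2-[4-(benzyloxy)phenyl]-3-{[4-(benzyloxy)phenyl](dimethoxy)methyl}indan-1-one (2,3-trans)
Conditions: Pd2(dba)3 (2 mol%), XPhos (5 mol%), NaOtBu (1.5 equiv), toluene, 70 °C
Reagents that add atoms: none
Why: Palladium-catalysed α-arylation of the ketone enolate at its only enolisable position C2; the new C2 centre should settle trans to the C3 side chain under the basic conditions (it is erased in step 7), and the ketal keeps the side-chain stereocentre non-acidic.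

Step 6
Reactants: 11 (2S,3R)-5,7-bis(benzyloxy)-2-[4-(benzyloxy)phenyl]-3-{[4-(benzyloxy)phenyl](dimethoxy)methyl}indan-1-one; 4 1,3-bis(benzyloxy)-5-bromobenzene
Product: 14 (1S,2S,3R)-5,7-bis(benzyloxy)-1-[3,5-bis(benzyloxy)phenyl]-2-[4-(benzyloxy)phenyl]-3-{[4-(benzyloxy)phenyl](dimethoxy)methyl}indan-1-ol, via [3,5-bis(benzyloxy)phenyl]magnesium bromide 12 (not isolated), via [3,5-bis(benzyloxy)phenyl]cerium dichloride 13 (not isolated)
Conditions: 4, Mg turnings, I2 (cat.), THF, 50 °C; transfer onto anhydrous CeCl3 slurry, THF, 0 °C, 1.5 h; cool to −78 °C, add 11, −78 → −20 °C; aq. NH4Cl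
Reagents that add atoms: none
Why: Magnesium insertion gives the aryl Grignard reagent, which is transmetalated to the organocerium for a 1,2-addition, chosen because the α-aryl ketone is hindered and easily enolised; the aryl group should enter anti to the neighbouring 2-aryl group, but this carbinol centre is also erased in step 7.

Step 7
Reactants: 14 (1S,2S,3R)-5,7-bis(benzyloxy)-1-[3,5-bis(benzyloxy)phenyl]-2-[4-(benzyloxy)phenyl]-3-{[4-(benzyloxy)phenyl](dimethoxy)methyl}indan-1-ol
Product: 15 (S)-4,6-bis(benzyloxy)-3-[3,5-bis(benzyloxy)phenyl]-2-[4-(benzyloxy)phenyl]-1-{[4-(benzyloxy)phenyl](dimethoxy)methyl}-1H-indene (same spatial arrangement at C1 as in 8; the descriptor changes only through CIP priorities)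
Conditions: Martin sulfurane (1.5 equiv), CH2Cl2, 0 °C → rt
Reagents that add atoms: none
Why: Sulfurane-mediated dehydration of the tertiary, doubly benzylic alcohol under neutral conditions; C2–H is the only β-hydrogen and lies anti to the hydroxyl, so only the tetrasubstituted C2=C3 alkene can form, and neither the ketal nor the allylic/benzylic C1–H is exposed to acid or base.

Step 8
Reactants: 15 (S)-4,6-bis(benzyloxy)-3-[3,5-bis(benzyloxy)phenyl]-2-[4-(benzyloxy)phenyl]-1-{[4-(benzyloxy)phenyl](dimethoxy)methyl}-1H-indene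
Product: 17 [(1R,2R,3R)-3-(3,5-dihydroxyphenyl)-4,6-dihydroxy-2-(4-hydroxyphenyl)-2,3-dihydro-1H-inden-1-yl](4-hydroxyphenyl)methanone, via (1R,2R,3R)-3-(3,5-dihydroxyphenyl)-1-[(4-hydroxyphenyl)(dimethoxy)methyl]-2-(4-hydroxyphenyl)indane-4,6-diol 16 (not isolated)
Conditions: H2 (5 bar), Pd(OH)2/C, NaHCO3 (solid), EtOAc–MeOH, rt; filter; PPTS (cat.), acetone–H2O, rt
Reagents that add atoms: water, O
Why: Heterogeneous syn-hydrogenation should deliver both hydrogens to the indene face opposite the bulky C1 side chain, which places the C2 and C3 aryl groups cis to it (a palladium-mediated suprafacial 1,3-hydrogen shift before reduction would lead to the same isomer), the six benzyl ethers are cleaved by hydrogenolysis in the same operation, and mild ketal hydrolysis then frees the ketone without enolisation at C1.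

Compound list
1 | N-methoxy-N-methylcyclopropanecarboxamide | CON(C)C(=O)C1CC1 | starting material
2 | [4-(benzyloxy)phenyl]magnesium bromide | Br[Mg]c1ccc(OCc2ccccc2)cc1 | starting material
3 | [4-(benzyloxy)phenyl](cyclopropyl)methanone | O=C(C1CC1)c1ccc(OCc2ccccc2)cc1 | intermediate
4 | 1,3-bis(benzyloxy)-5-bromobenzene | Brc1cc(OCc2ccccc2)cc(OCc2ccccc2)c1 | starting material
5 | [3,5-bis(benzyloxy)phenyl]lithium | [Li]c1cc(OCc2ccccc2)cc(OCc2ccccc2)c1 | intermediate (not isolated)
6 | rac-[3,5-bis(benzyloxy)phenyl][4-(benzyloxy)phenyl](cyclopropyl)methanol | OC(C1CC1)(c1ccc(OCc2ccccc2)cc1)c1cc(OCc2ccccc2)cc(OCc2ccccc2)c1 | intermediate (not isolated)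
7 | 6,8-bis(benzyloxy)-4-[4-(benzyloxy)phenyl]-1,2-dihydronaphthalene | C1=C(c2ccc(OCc3ccccc3)cc2)c2cc(OCc3ccccc3)cc(OCc3ccccc3)c2CC1 | intermediate
8 | (R)-4,6-bis(benzyloxy)-1-{[4-(benzyloxy)phenyl](dimethoxy)methyl}indane | COC(OC)(c1ccc(OCc2ccccc2)cc1)[C@H]1c2cc(OCc3ccccc3)cc(OCc3ccccc3)c2CC1 | intermediate
9 | (R)-5,7-bis(benzyloxy)-3-{[4-(benzyloxy)phenyl](dimethoxy)methyl}indan-1-one | COC(OC)(c1ccc(OCc2ccccc2)cc1)[C@H]1c2cc(OCc3ccccc3)cc(OCc3ccccc3)c2C(=O)C1 | intermediate
10 | 1-(benzyloxy)-4-bromobenzene | Brc1ccc(OCc2ccccc2)cc1 | starting material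
11 | (2S,3R)-5,7-bis(benzyloxy)-2-[4-(benzyloxy)phenyl]-3-{[4-(benzyloxy)phenyl](dimethoxy)methyl}indan-1-one | COC(OC)(c1ccc(OCc2ccccc2)cc1)[C@H]1c2cc(OCc3ccccc3)cc(OCc3ccccc3)c2C(=O)[C@@H]1c1ccc(OCc2ccccc2)cc1 | intermediate
12 | [3,5-bis(benzyloxy)phenyl]magnesium bromide | Br[Mg]c1cc(OCc2ccccc2)cc(OCc2ccccc2)c1 | intermediate (not isolated)
13 | [3,5-bis(benzyloxy)phenyl]cerium dichloride | Cl[Ce](Cl)c1cc(OCc2ccccc2)cc(OCc2ccccc2)c1 | intermediate (not isolated)
14 | (1S,2S,3R)-5,7-bis(benzyloxy)-1-[3,5-bis(benzyloxy)phenyl]-2-[4-(benzyloxy)phenyl]-3-{[4-(benzyloxy)phenyl](dimethoxy)methyl}indan-1-ol | COC(OC)(c1ccc(OCc2ccccc2)cc1)[C@H]1c2cc(OCc3ccccc3)cc(OCc3ccccc3)c2[C@@](O)(c2cc(OCc3ccccc3)cc(OCc3ccccc3)c2)[C@@H]1c1ccc(OCc2ccccc2)cc1 | intermediate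
15 | (S)-4,6-bis(benzyloxy)-3-[3,5-bis(benzyloxy)phenyl]-2-[4-(benzyloxy)phenyl]-1-{[4-(benzyloxy)phenyl](dimethoxy)methyl}-1H-indene | COC(OC)(c1ccc(OCc2ccccc2)cc1)[C@H]1c2cc(OCc3ccccc3)cc(OCc3ccccc3)c2C(c2cc(OCc3ccccc3)cc(OCc3ccccc3)c2)=C1c1ccc(OCc2ccccc2)cc1 | intermediate
16 | (1R,2R,3R)-3-(3,5-dihydroxyphenyl)-1-[(4-hydroxyphenyl)(dimethoxy)methyl]-2-(4-hydroxyphenyl)indane-4,6-diol (all-cis) | COC(OC)(c1ccc(O)cc1)[C@H]1c2cc(O)cc(O)c2[C@@H](c2cc(O)cc(O)c2)[C@H]1c1ccc(O)cc1 | intermediate (not isolated)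
17 | [(1R,2R,3R)-3-(3,5-dihydroxyphenyl)-4,6-dihydroxy-2-(4-hydroxyphenyl)-2,3-dihydro-1H-inden-1-yl](4-hydroxyphenyl)methanone, all-cis | O=C(c1ccc(O)cc1)[C@H]1c2cc(O)cc(O)c2[C@@H](c2cc(O)cc(O)c2)[C@H]1c1ccc(O)cc1 | target

Total step count: 8
Longest linear sequence: 8 steps (1 → 3 → 7 → 8 → 9 → 11 → 14 → 15 → 17)

Steps most likely to fail

Step 3 (key step). Two processes may go wrong. Facial discrimination in the transfer of the iodane to the alkene may be insufficient, which erodes the ee. Methanol may also capture the benzylic cation syn to iodine, after which the 4-benzyloxyphenyl group migrates instead of the ring carbon and the ring is not contracted. The fallback sets out from 7 and comes back at 8; it fixes the migrating bond through a trans amino alcohol. Shi epoxidation (fructose-derived ketone of the enantiomeric series that gives the (1R,2S)-epoxide, Oxone, K2CO3 buffer, MeCN–dimethoxymethane–H2O, 0 °C) should give (1R,2S)-5,7-bis(benzyloxy)-1-[4-(benzyloxy)phenyl]-1,2-epoxy-1,2,3,4-tetrahydronaphthalene F1. NaN3 in DMF–H2O at 60 °C should open it by SN2 attack at the secondary C2 to (1R,2R)-2-azido-5,7-bis(benzyloxy)-1-[4-(benzyloxy)phenyl]-1,2,3,4-tetrahydronaphthalen-1-ol F2. Staudinger reduction (PMe3, THF–H2O) gives the trans amino alcohol (1R,2R)-2-amino-5,7-bis(benzyloxy)-1-[4-(benzyloxy)phenyl]-1,2,3,4-tetrahydronaphthalen-1-ol F3. Tiffeneau–Demjanov semipinacol rearrangement (NaNO2, AcOH–H2O, 0 °C) should then contract the ring with inversion at C2, because in the trans isomer only the C1–C8a ring bond can be antiperiplanar to the diazonium group; it gives (R)-[4-(benzyloxy)phenyl][4,6-bis(benzyloxy)indan-1-yl]methanone F4. Ketalisation under aprotic conditions (MeOSiMe3, cat. TMSOTf, CH2Cl2, −78 °C) returns 8.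

Step 4. The acid-labile ketal may be lost to the acidic hydroquinone by-product, or the benzylic cation may lose a proton (dehydrogenation to the indene) and be over-oxidised. The fallback sets out from 8 and comes back at 9; it makes the dehydrogenation the intended path. DDQ (1.1 equiv) in dry dioxane over NaHCO3 should give (R)-4,6-bis(benzyloxy)-1-{[4-(benzyloxy)phenyl](dimethoxy)methyl}-1H-indene F5. Mukaiyama hydration (Co(acac)2, PhSiH3, O2, THF) places the hydroxyl at the benzylic carbon and gives (3R)-5,7-bis(benzyloxy)-3-{[4-(benzyloxy)phenyl](dimethoxy)methyl}indan-1-ol F6 as a mixture of carbinol epimers. Dess–Martin periodinane with NaHCO3 then gives 9.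

Step 8. Palladium may hydrogenolyse the benzylic C–O bonds of the ketal, or reduction of the tetrasubstituted alkene may stall once the phenols are free. The fallback sets out from 15 and comes back at 17; it separates saturation from deprotection and removes the benzyl groups without hydrogen. Hydrogenation over PtO2 (H2, EtOAc, rt) should give the all-cis (1R,2R,3R)-4,6-bis(benzyloxy)-3-[3,5-bis(benzyloxy)phenyl]-2-[4-(benzyloxy)phenyl]-1-{[4-(benzyloxy)phenyl](dimethoxy)methyl}indane F7. PPTS in wet acetone gives the hexa-O-benzyl derivative of the target, F8. BCl3 with pentamethylbenzene in CH2Cl2 at −78 °C then removes the six benzyl groups to give 17.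

Further compounds
F1 | step 3 | (1R,2S)-5,7-bis(benzyloxy)-1-[4-(benzyloxy)phenyl]-1,2-epoxy-1,2,3,4-tetrahydronaphthalene | C1Cc2c(OCc3ccccc3)cc(OCc3ccccc3)cc2[C@@]2(c3ccc(OCc4ccccc4)cc3)O[C@@H]12
F2 | step 3 | (1R,2R)-2-azido-5,7-bis(benzyloxy)-1-[4-(benzyloxy)phenyl]-1,2,3,4-tetrahydronaphthalen-1-ol | [N-]=[N+]=N[C@@H]1CCc2c(OCc3ccccc3)cc(OCc3ccccc3)cc2[C@]1(O)c1ccc(OCc2ccccc2)cc1
F3 | step 3 | (1R,2R)-2-amino-5,7-bis(benzyloxy)-1-[4-(benzyloxy)phenyl]-1,2,3,4-tetrahydronaphthalen-1-ol | N[C@@H]1CCc2c(OCc3ccccc3)cc(OCc3ccccc3)cc2[C@]1(O)c1ccc(OCc2ccccc2)cc1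
F4 | step 3 | (R)-[4-(benzyloxy)phenyl][4,6-bis(benzyloxy)indan-1-yl]methanone | O=C(c1ccc(OCc2ccccc2)cc1)[C@H]1c2cc(OCc3ccccc3)cc(OCc3ccccc3)c2CC1
F5 | step 4 | (R)-4,6-bis(benzyloxy)-1-{[4-(benzyloxy)phenyl](dimethoxy)methyl}-1H-indene | COC(OC)(c1ccc(OCc2ccccc2)cc1)[C@H]1c2cc(OCc3ccccc3)cc(OCc3ccccc3)c2C=C1
F6 | step 4 | (3R)-5,7-bis(benzyloxy)-3-{[4-(benzyloxy)phenyl](dimethoxy)methyl}indan-1-ol, mixture of epimers at C1 | COC(OC)(c1ccc(OCc2ccccc2)cc1)[C@H]1c2cc(OCc3ccccc3)cc(OCc3ccccc3)c2C(O)C1
F7 | step 8 | (1R,2R,3R)-4,6-bis(benzyloxy)-3-[3,5-bis(benzyloxy)phenyl]-2-[4-(benzyloxy)phenyl]-1-{[4-(benzyloxy)phenyl](dimethoxy)methyl}indane | COC(OC)(c1ccc(OCc2ccccc2)cc1)[C@H]1c2cc(OCc3ccccc3)cc(OCc3ccccc3)c2[C@@H](c2cc(OCc3ccccc3)cc(OCc3ccccc3)c2)[C@H]1c1ccc(OCc2ccccc2)cc1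
F8 | step 8 | hexa-O-benzyl derivative of the target, (1R,2R,3R) | O=C(c1ccc(OCc2ccccc2)cc1)[C@H]1c2cc(OCc3ccccc3)cc(OCc3ccccc3)c2[C@@H](c2cc(OCc3ccccc3)cc(OCc3ccccc3)c2)[C@H]1c1ccc(OCc2ccccc2)cc1
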